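Write the balance of the reagent, the limiting reagent here, in fractions of the substrate charge: reagent left equals reagent charged minus product made, one for one, as the red run shows by standing at 39.9% product on a charge of 0.40 equiv.

| setting | violet | red | flask |
|---|---|---|---|
| substrate | 0.24 M | 0.24 M | 0.24 M |
| reagent | 0.80 equiv | 0.40 equiv | 0.800 equiv |
| free catalyst | 1.2 mol% | 1.2 mol% | 1.2 mol% |
| remark | the very flask that is asked about, followed so far | run made earlier |  |

violet run (percent of the substrate charged)

| time / s | product / % | substrate / % |
|---|---|---|
| 10.0 | 68.8 | 31.2 |
| 12.0 | 72.5 | 28.1 |
| 30.0 | 79.0 | 19.9 |

red run (percent of the substrate charged)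

| time / min | product / % | substrate / % |
|---|---|---|
| 0.333 | 39.9 | 60.0 |
| 0.833 | 39.7 | 59.4 |
| 1.50 | 40.3 | 59.5 |
| 2.50 | 39.9 | 59.0 |

(scatter of a reading: 0.5 percentage points)

* apparent order in reagent when 50% of the substrate are converted (percent change of the rate of making product for one percent more reagent charged)
* apparent order in free catalyst when 50% of the substrate are converted (percent change of the rate of making product for one percent more free catalyst charged)

In the violet flask at 50% conversion the balance leaves 0.300 of reagent, so one percent more charged raises that remainder by 2.67 percent. This ratio of reagent charged to reagent left, the leverage of the charge, multiplies the order the rate has in reagent left, while the substrate left at that conversion stays put.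

A first estimate takes that order as one, which makes the answer the leverage itself. The objection comes from the violet readings. Over the first 10.0 s the substrate decays at 0.116 /s on average, with reagent left near 0.350 as a logarithmic mean, and from 10.0 s to 12.0 s it decays at 0.0523 /s with 0.0935 left. Per unit of reagent the later decay is faster by a factor of 1.68, although the later step rests on a drop of 3.1 percentage points with a scatter of 0.71 points, so a reading of order one looks too high. The two decays instead give an order of 0.606, hence 1.62 for the apparent order. That still assumes first order in substrate, and the raw product rates, which ignore substrate, give an order near 0.995, so the estimate here stays at 1.62, with the leverage of 2.67 as its high side. For free catalyst, first order stays a guess.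

The forecast says 2.6 (1.9 to 2.9) and 1 (0.6 to 1.2), reasoning that “One percent more charge therefore raises remaining reagent” by about 2.7 percent, which puts it above the 1.62 reckoned here.

The flask gives 1.4 in reagent and 0.73 in free catalyst.

    substrate + free catalyst ⇌ catalyst intermediate A (K = 10.8 /M, k = 180 /M/s)
    reagent + catalyst intermediate A → catalyst intermediate B (k = 304 /M/s)
    catalyst intermediate B → free catalyst + product (k = 971 /s)
    2 free catalyst ⇌ resting dimer, settled at all times (K = 410 /M)

At 0.0585 min catalyst intermediate A in this flask falls back 0.57 times as fast as it goes on. Divided by the leverage, the result leaves an order of 0.517 in reagent left. With a fraction 0.7 of the substrate converted the same balance leaves 0.100 of reagent in this flask, a third of the remainder at 50%, the leverage there is 8.00, and the rate stands at 0.33 of its value at 50%.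

The readings were generated by integration from invented constants.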